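**Strategy.** The pyran ring C is cut at C4–C4a and O1–C2. This splits the flavan into a phloroglucinol-derived phenol (ring A with O1) and a cinnamaldehyde that carries ring B and C2–C3–C4. The key step reunites them in one operation: boron-templated ortho-hydroxyalkylation, loss of water to an ortho-quinone methide and oxa-6π electrocyclisation give a flav-3-ene. It exploits the O1–C8a=C4a enol unit of the symmetric ring A as a 1,3-C,O-dinucleophile. The C3=C4 alkene is then turned into the flavan-3-one, whose C2 is epimerisable. One asymmetric transfer hydrogenation with dynamic kinetic resolution therefore sets the cis-(2R,3R) pair. Steglich esterification with silyl-protected ferulic acid and fluoride deprotection finish the synthesis.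

Key step: step 5

Abbreviations: TBS = tert-butyldimethylsilyl, TBSO = tert-butyldimethylsilyloxy. Flavan numbering is used throughout (O1, C2, C3, C4, C4a, C5–C8, C8a, ring B primed).

Assumption: in step 7 the sense of induction is assigned by analogy with aryl ketones, the π-rich C2 side of the flavan-3-one taking the place of the aryl group, which calls for the (R,R)-catalyst; should the opposite sense hold, the (S,S)-catalyst is used and nothing else changes.

Step 1
Reactants: 1 phloroglucinol (benzene-1,3,5-triol)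
Product: 2 3,5-bis(TBSO)phenol
Conditions: TBSCl (2.0 equiv), imidazole, DMF, 0 °C → rt
Reagents that add atoms: tert-butyldimethylsilyl chloride (TBSCl), CC(C)(C)[Si](C)(C)Cl
Why: Silyl ether formation on a C3-symmetric triol is statistical, so two equivalents of TBSCl should give mainly the bis-ether, which is separable from the mono- and tris-ethers by chromatography.

Step 2
Reactants: 3 3,4,5-trihydroxybenzaldehyde
Product: 4 3,5-dihydroxy-4-methoxybenzaldehyde
Conditions: MeI (1.05 equiv), Li2CO3, DMF, 40 °C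
Reagents that add atoms: methyl iodide (MeI), CI
Why: In this Williamson ether synthesis under weak-base control the 4-OH, para to the formyl group, is the most acidic of the three hydroxyls, so mainly its phenoxide forms and is methylated.

Step 3
Reactants: 4 3,5-dihydroxy-4-methoxybenzaldehyde
Product: 5 3,5-bis(TBSO)-4-methoxybenzaldehyde
Conditions: TBSCl (2.4 equiv), imidazole, DMF, rt
Reagents that add atoms: tert-butyldimethylsilyl chloride (TBSCl), CC(C)(C)[Si](C)(C)Cl
Why: Imidazole-promoted silyl ether formation caps both remaining phenols with a group that can later be removed without touching a cinnamate alkene.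

Step 4
Reactants: 5 3,5-bis(TBSO)-4-methoxybenzaldehyde
Product: 6 (E)-3-[3,5-bis(TBSO)-4-methoxyphenyl]prop-2-enal
Conditions: Ph3P=CHCHO (1.1 equiv), toluene, 90 °C
Reagents that add atoms: (triphenylphosphoranylidene)acetaldehyde, O=CC=P(c1ccccc1)(c1ccccc1)c1ccccc1
Why: Wittig olefination with a stabilised ylide should give the E-enal, and only a slight excess of ylide is used to limit a second homologation.

Step 5
Reactants: 2 3,5-bis(TBSO)phenol; 6 (E)-3-[3,5-bis(TBSO)-4-methoxyphenyl]prop-2-enal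
Product: 9 (±)-2-[3,5-bis(TBSO)-4-methoxyphenyl]-5,7-bis(TBSO)-2H-chromene (flav-3-ene), via benzodioxaborin 7 (not isolated), via ortho-quinone methide 8 (not isolated)
Conditions: C6F5B(OH)2 (20 mol %), Ph2P(O)OH (20 mol %), toluene, 90 °C
Reagents that add atoms: none
Why: The boronic acid ties the phenol oxygen of 2 and the carbonyl oxygen of 6 together, so the ring A carbon ortho to the hydroxyl adds to the aldehyde carbon through a six-membered transition state and gives benzodioxaborin 7 (C4–C4a bond). Acid-assisted loss of the boronic acid from 7 gives ortho-quinone methide 8, whose O=C8a–C4a=C4–C3=C2 oxatriene closes by a thermal disrotatory oxa-6π electrocyclisation (O1–C2 bond), which forms pyran ring C with rearomatisation of ring A as the driving force. This is the known formal [3+3] chromene synthesis from phenols and α,β-unsaturated aldehydes (Knoevenagel-type condensation/oxa-6π electrocyclisation) under boronic acid/Brønsted acid co-catalysis. The only new stereocentre, C2, is formed without control and 9 is racemic by design, because C2 becomes epimerisable in the flavan-3-one made in step 6 and is fixed in step 7. The step needs 1,2- over 1,4-addition and ortho over para attack, both secured by the boron tether, and the two ortho carbons of 2 are equivalent by symmetry, so one regioisomer should result. The silyl ethers keep the other two oxygens of ring A out of the condensation, so only one annulation can take place.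

Step 6
Reactants: 9 (±)-2-[3,5-bis(TBSO)-4-methoxyphenyl]-5,7-bis(TBSO)-2H-chromene
Product: 11 (±)-2-[3,5-bis(TBSO)-4-methoxyphenyl]-5,7-bis(TBSO)chroman-3-one (flavan-3-one), via epoxide 10 (not isolated)
Conditions: DMDO (1.05 equiv, acetone), CH2Cl2, −40 → 0 °C; volatiles removed; then BF3·OEt2 (10 mol %), CH2Cl2, −78 °C
Reagents that add atoms: dimethyldioxirane (DMDO), CC1(C)OO1
Why: Neutral epoxidation of the electron-rich C3=C4 styrene bond is followed by a Meinwald rearrangement, in which the Lewis acid opens 10 at C4 to the cation stabilised by the 5- and 7-silyloxy groups and a 1,2-hydride shift from C3 gives the ketone, so the facial selectivity of the epoxidation does not matter.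

Step 7
Reactants: 11 (±)-2-[3,5-bis(TBSO)-4-methoxyphenyl]-5,7-bis(TBSO)chroman-3-one
Product: 12 (2R,3R)-2-[3,5-bis(TBSO)-4-methoxyphenyl]-5,7-bis(TBSO)chroman-3-ol (cis)
Conditions: (R,R)-Ts-DENEB (oxo-tethered Ru–TsDPEN, 2 mol %), HCO2H/Et3N (5:2), CH2Cl2, 30 °C, argon
Reagents that add atoms: none
Why: In this Noyori–Ikariya asymmetric transfer hydrogenation with dynamic kinetic resolution, C2–H (α to the ketone, benzylic and α to O1) lets the enantiomers of 11 interconvert through the enol, while the catalyst fixes the face of hydride delivery at C3 (3R) and should reduce only the (2R)-ketone quickly, because only there is that face anti to the C2 aryl group, which gives the cis-(2R,3R)-alcohol.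

Step 8
Reactants: 13 (E)-ferulic acid
Product: 15 (E)-4-O-TBS-ferulic acid, via silyl ester 14 (not isolated)
Conditions: TBSCl (2.3 equiv), imidazole, DMF, rt; then AcOH/THF/H2O, rt
Reagents that add atoms: tert-butyldimethylsilyl chloride (TBSCl), CC(C)(C)[Si](C)(C)Cl
Why: Exhaustive silylation followed by selective hydrolysis works because a silyl ester is far more labile to aqueous acid than an aryl silyl ether.

Step 9
Reactants: 12 (2R,3R)-2-[3,5-bis(TBSO)-4-methoxyphenyl]-5,7-bis(TBSO)chroman-3-ol; 15 (E)-4-O-TBS-ferulic acid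
Product: 16 (2R,3R)-2-[3,5-bis(TBSO)-4-methoxyphenyl]-5,7-bis(TBSO)chroman-3-yl (E)-4-O-TBS-ferulate
Conditions: DCC, DMAP (cat.), CH2Cl2, 0 °C → rt
Reagents that add atoms: none
Why: Steglich esterification acylates the only free hydroxyl at oxygen, so the C3–O bond, both stereocentres and the E-alkene are untouched.

Step 10
Reactants: 16 (2R,3R)-2-[3,5-bis(TBSO)-4-methoxyphenyl]-5,7-bis(TBSO)chroman-3-yl (E)-4-O-TBS-ferulate
Product: 17 4'-O-methylepigallocatechin-3-O-ferulate
Conditions: Et3N·3HF (excess), THF, 0 °C → rt, argon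
Reagents that add atoms: none
Why: Fluoride-mediated desilylation under slightly acidic, non-reducing conditions should free all five phenols while sparing the ester, the cinnamate alkene, both methyl ethers and the stereocentres.

**Compound list**

1 | phloroglucinol | Oc1cc(O)cc(O)c1 | starting material
2 | 3,5-bis(TBSO)phenol | Oc1cc(O[Si](C)(C)C(C)(C)C)cc(O[Si](C)(C)C(C)(C)C)c1 | intermediate
3 | 3,4,5-trihydroxybenzaldehyde | O=Cc1cc(O)c(O)c(O)c1 | starting material
4 | 3,5-dihydroxy-4-methoxybenzaldehyde | COc1c(O)cc(C=O)cc1O | intermediate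
5 | 3,5-bis(TBSO)-4-methoxybenzaldehyde | COc1c(O[Si](C)(C)C(C)(C)C)cc(C=O)cc1O[Si](C)(C)C(C)(C)C | intermediate
6 | (E)-3-[3,5-bis(TBSO)-4-methoxyphenyl]prop-2-enal | COc1c(O[Si](C)(C)C(C)(C)C)cc(/C=C/C=O)cc1O[Si](C)(C)C(C)(C)C | intermediate
7 | (±)-2-(pentafluorophenyl)-4-[(E)-2-(3,5-bis(TBSO)-4-methoxyphenyl)ethenyl]-5,7-bis(TBSO)-4H-1,3,2-benzodioxaborinine (not isolated) | COc1c(O[Si](C)(C)C(C)(C)C)cc(/C=C/C2OB(c3c(F)c(F)c(F)c(F)c3F)Oc3cc(O[Si](C)(C)C(C)(C)C)cc(O[Si](C)(C)C(C)(C)C)c32)cc1O[Si](C)(C)C(C)(C)C | intermediate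
8 | 6-[(E)-3-(3,5-bis(TBSO)-4-methoxyphenyl)prop-2-enylidene]-3,5-bis(TBSO)cyclohexa-2,4-dien-1-one, ortho-quinone methide (not isolated) | COc1c(O[Si](C)(C)C(C)(C)C)cc(/C=C/C=C2C(=O)C=C(O[Si](C)(C)C(C)(C)C)C=C2O[Si](C)(C)C(C)(C)C)cc1O[Si](C)(C)C(C)(C)C | intermediate
9 | (±)-2-[3,5-bis(TBSO)-4-methoxyphenyl]-5,7-bis(TBSO)-2H-chromene | COc1c(O[Si](C)(C)C(C)(C)C)cc(C2C=Cc3c(O[Si](C)(C)C(C)(C)C)cc(O[Si](C)(C)C(C)(C)C)cc3O2)cc1O[Si](C)(C)C(C)(C)C | intermediate
10 | (±)-3,4-epoxy-2-[3,5-bis(TBSO)-4-methoxyphenyl]-5,7-bis(TBSO)chroman, relative configuration immaterial (not isolated) | COc1c(O[Si](C)(C)C(C)(C)C)cc(C2Oc3cc(O[Si](C)(C)C(C)(C)C)cc(O[Si](C)(C)C(C)(C)C)c3C3OC32)cc1O[Si](C)(C)C(C)(C)C | intermediate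
11 | (±)-2-[3,5-bis(TBSO)-4-methoxyphenyl]-5,7-bis(TBSO)chroman-3-one | COc1c(O[Si](C)(C)C(C)(C)C)cc(C2Oc3cc(O[Si](C)(C)C(C)(C)C)cc(O[Si](C)(C)C(C)(C)C)c3CC2=O)cc1O[Si](C)(C)C(C)(C)C | intermediate
12 | (2R,3R)-2-[3,5-bis(TBSO)-4-methoxyphenyl]-5,7-bis(TBSO)chroman-3-ol | O[C@@H]1Cc2c(O[Si](C)(C)C(C)(C)C)cc(O[Si](C)(C)C(C)(C)C)cc2O[C@@H]1c1cc(O[Si](C)(C)C(C)(C)C)c(OC)c(O[Si](C)(C)C(C)(C)C)c1 | intermediate
13 | (E)-ferulic acid | COc1cc(/C=C/C(=O)O)ccc1O | starting material
14 | tert-butyldimethylsilyl (E)-4-O-TBS-ferulate (not isolated) | COc1cc(/C=C/C(=O)O[Si](C)(C)C(C)(C)C)ccc1O[Si](C)(C)C(C)(C)C | intermediate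
15 | (E)-4-O-TBS-ferulic acid | COc1cc(/C=C/C(=O)O)ccc1O[Si](C)(C)C(C)(C)C | intermediate
16 | penta-TBS-protected 4'-O-methylepigallocatechin-3-O-ferulate | COc1cc(/C=C/C(=O)O[C@@H]2Cc3c(O[Si](C)(C)C(C)(C)C)cc(O[Si](C)(C)C(C)(C)C)cc3O[C@@H]2c2cc(O[Si](C)(C)C(C)(C)C)c(OC)c(O[Si](C)(C)C(C)(C)C)c2)ccc1O[Si](C)(C)C(C)(C)C | intermediate
17 | 4'-O-methylepigallocatechin-3-O-ferulate | COc1cc(/C=C/C(=O)O[C@@H]2Cc3c(O)cc(O)cc3O[C@@H]2c2cc(O)c(OC)c(O)c2)ccc1O | target

**Step count.** Total: 10 steps. Longest linear sequence: 8 steps (steps 2, 3, 4, 5, 6, 7, 9 and 10, from 3,4,5-trihydroxybenzaldehyde).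

**Steps most likely to fail**

1. Step 7.
   - What may go wrong: epimerisation at C2 may lag behind the reduction. The catalyst may also discriminate poorly between the faces of a ketone flanked by two sp3 carbons. Either would erode enantiomeric and cis/trans purity. Slow loss of aryl silyl ethers in the formate medium is a further risk.
   - Fallback (substrate-controlled reduction plus classical resolution): it sets out from 11. L-Selectride in THF at −78 °C delivers hydride anti to the C2 aryl group and should give the racemic cis-flavan-3-ol F1. Esterification with (S)-O-methylmandelic acid (DCC, DMAP, CH2Cl2, 0 °C) gives the (2R,3R)-O-methylmandelate F2 and the (2S,3S)-O-methylmandelate F3, which are separated by chromatography. Reductive cleavage of F2 with DIBAL-H in CH2Cl2 at −78 °C, which leaves the aryl silyl ethers alone, comes back to the route at 12.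

2. Step 5.
   - What may go wrong: conjugate Friedel–Crafts addition at the β-carbon of the enal, oligomerisation of the ortho-quinone methide, or acid-induced attack of unreacted phenol on the electron-rich flavene.
   - Fallback (aryl propargyl ether rearrangement): it sets out from 5 and 2. Ethynylmagnesium bromide in THF at 0 °C adds to 5 and gives the racemic propargylic alcohol F4. Mitsunobu etherification with 2 (DIAD, PPh3, THF) gives the aryl propargyl ether F5. Heating in N,N-diethylaniline at 160 °C starts a Claisen rearrangement, enolisation and 1,5-hydrogen shift to the same ortho-quinone methide 8. This intermediate closes by oxa-6π electrocyclisation, so C4–C4a and O1–C2 again form in one operation without acid or free phenol. The fallback comes back to the route at 9.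

3. Step 6.
   - What may go wrong: over-oxidation of the electron-rich rings or of the enol of the product, solvolytic opening of the very labile epoxide in place of the hydride shift, or ring contraction by migration of C2.
   - Fallback (hydroboration/oxidation): it sets out from 9. BH3·THF at 0 °C, followed by NaBO3·4H2O as a mild oxidant that spares the aryl silyl ethers, places the hydroxyl at C3 anti to the aryl group and gives the racemic trans-flavan-3-ol F6. Dess–Martin oxidation (NaHCO3, CH2Cl2) comes back to the route at 11.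

**Further compounds**

F1 | step 7 | (±)-cis-2-[3,5-bis(TBSO)-4-methoxyphenyl]-5,7-bis(TBSO)chroman-3-ol (both enantiomers) | O[C@@H]1Cc2c(O[Si](C)(C)C(C)(C)C)cc(O[Si](C)(C)C(C)(C)C)cc2O[C@@H]1c1cc(O[Si](C)(C)C(C)(C)C)c(OC)c(O[Si](C)(C)C(C)(C)C)c1.O[C@H]1Cc2c(O[Si](C)(C)C(C)(C)C)cc(O[Si](C)(C)C(C)(C)C)cc2O[C@H]1c1cc(O[Si](C)(C)C(C)(C)C)c(OC)c(O[Si](C)(C)C(C)(C)C)c1
F2 | step 7 | (2R,3R)-2-[3,5-bis(TBSO)-4-methoxyphenyl]-5,7-bis(TBSO)chroman-3-yl (S)-2-methoxy-2-phenylacetate | CO[C@H](C(=O)O[C@@H]1Cc2c(O[Si](C)(C)C(C)(C)C)cc(O[Si](C)(C)C(C)(C)C)cc2O[C@@H]1c1cc(O[Si](C)(C)C(C)(C)C)c(OC)c(O[Si](C)(C)C(C)(C)C)c1)c1ccccc1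
F3 | step 7 | (2S,3S)-2-[3,5-bis(TBSO)-4-methoxyphenyl]-5,7-bis(TBSO)chroman-3-yl (S)-2-methoxy-2-phenylacetate | CO[C@H](C(=O)O[C@H]1Cc2c(O[Si](C)(C)C(C)(C)C)cc(O[Si](C)(C)C(C)(C)C)cc2O[C@H]1c1cc(O[Si](C)(C)C(C)(C)C)c(OC)c(O[Si](C)(C)C(C)(C)C)c1)c1ccccc1
F4 | step 5 | (±)-1-[3,5-bis(TBSO)-4-methoxyphenyl]prop-2-yn-1-ol | C#CC(O)c1cc(O[Si](C)(C)C(C)(C)C)c(OC)c(O[Si](C)(C)C(C)(C)C)c1
F5 | step 5 | (±)-1-[3,5-bis(TBSO)-4-methoxyphenyl]prop-2-yn-1-yl 3,5-bis(TBSO)phenyl ether | C#CC(Oc1cc(O[Si](C)(C)C(C)(C)C)cc(O[Si](C)(C)C(C)(C)C)c1)c1cc(O[Si](C)(C)C(C)(C)C)c(OC)c(O[Si](C)(C)C(C)(C)C)c1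
F6 | step 6 | (±)-trans-2-[3,5-bis(TBSO)-4-methoxyphenyl]-5,7-bis(TBSO)chroman-3-ol (both enantiomers) | O[C@H]1Cc2c(O[Si](C)(C)C(C)(C)C)cc(O[Si](C)(C)C(C)(C)C)cc2O[C@@H]1c1cc(O[Si](C)(C)C(C)(C)C)c(OC)c(O[Si](C)(C)C(C)(C)C)c1.O[C@@H]1Cc2c(O[Si](C)(C)C(C)(C)C)cc(O[Si](C)(C)C(C)(C)C)cc2O[C@H]1c1cc(O[Si](C)(C)C(C)(C)C)c(OC)c(O[Si](C)(C)C(C)(C)C)c1
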